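The route rests on cutting the C5–C10 and C8–C9 bonds of the trans-fused decalin: ring A (C1–C5, C10) and ring B (C5–C10) both form when the C9=C10 (E)-enoate of an open-chain triene adds across its C5=C6–C7=C8 2-silyloxy diene. This single thermal cycloaddition creates C5, C8, C9 and the quaternary C10, the ring fusion and the C9 carbon branch (C11) cis to the C10 methyl, and leaves a C7 enol ether for the Δ7 alkene. The precursor is an acyclic methyl 3,7,7-trimethyldodeca-2,8,10-trienoate whose C1–C4 tether carries the pantolactone-derived C3 silyloxy centre beside the C4 gem-dimethyl carbon; that centre sets the absolute configuration.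

Key step: step 11

Remarks on the chemistry:
- Labdane numbering is used throughout (C11 on C9, C17 on C8, C20 on C10). The target is an ent-labdane, (3R,5S,9R,10S,13E), with an equatorial 3-hydroxyl; ent- names follow the usual convention.
- (S)-Pantolactone supplies 3R with unchanged geometry; only the CIP ranking of the two carbon neighbours changes once C2 becomes CH2.
- The (E)-enoate geometry is installed by a stereoretentive cross-coupling, not by olefination of a methyl ketone.
- The C9 vinyl group is made before the Δ7 alkene exists, so no β,γ-unsaturated C11 aldehyde is handled.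
- 30-Hydroxytriacontanoic acid and methyl but-2-ynoate are taken as purchasable; the acyl chain is C30.

Step 1
Reactants: 1 methyl but-2-ynoate
Product: 2 methyl (2E)-3-(tributylstannyl)but-2-enoate
Conditions: Bu3SnH, LDA, THF, −40 °C; CuBr·SMe2, −78 °C; then 1, MeOH, −78 °C
Reagents that add atoms: tributyltin hydride, CCCC[SnH](CCCC)CCCC
Why: Stannylcupration of an ynoate (conjugate syn-addition of a stannylcopper reagent) with in-situ protonation of the alkenylcopper at −78 °C, before it can isomerise, should place tin trans to the ester (kinetic E adduct).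

Step 2
Reactants: 2 methyl (2E)-3-(tributylstannyl)but-2-enoate
Product: 3 methyl (2E)-3-iodobut-2-enoate
Conditions: I2, CH2Cl2, 0 °C
Reagents that add atoms: iodine, II
Why: Iododestannylation (ipso electrophilic substitution at the sp2 carbon) proceeds with retention and should give the (E)-iodide.

Step 3
Reactants: 3 methyl (2E)-3-iodobut-2-enoate (part of the batch)
Product: 4 (2E)-3-iodobut-2-en-1-ol
Conditions: DIBAL-H, CH2Cl2, −78 °C; Rochelle salt
Reagents that add atoms: none
Why: DIBAL-H reduces the enoate 1,2 to the allylic alcohol at −78 °C without touching the C–I bond or the alkene geometry.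

Step 4
Reactants: 5 (S)-(+)-pantolactone
Product: 6 (3S)-4,4-dimethyl-3-[(triisopropylsilyl)oxy]oxolan-2-one
Conditions: TIPSOTf, 2,6-lutidine, CH2Cl2, 0 °C → rt
Reagents that add atoms: triisopropylsilyl trifluoromethanesulfonate, CC(C)[Si](OS(=O)(=O)C(F)(F)F)(C(C)C)C(C)C
Why: Silyl triflate/lutidine silylation of the hindered α-hydroxy lactone breaks no bond at the stereocentre.

Step 5
Reactants: 6 (3S)-4,4-dimethyl-3-[(triisopropylsilyl)oxy]oxolan-2-one
Product: 7 (3S)-4,4-dimethyl-3-[(triisopropylsilyl)oxy]oxolan-2-ol (lactol, both anomers)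
Conditions: DIBAL-H (1.1 equiv), CH2Cl2, −78 °C
Reagents that add atoms: none
Why: Partial reduction of the lactone stops at the aluminium hemiacetal at −78 °C and should give the lactol on work-up.

Step 6
Reactants: 7 (3S)-4,4-dimethyl-3-[(triisopropylsilyl)oxy]oxolan-2-ol
Product: 8 (3R)-2,2-dimethyl-3-[(triisopropylsilyl)oxy]pent-4-en-1-ol
Conditions: Ph3PCH3Br, KOtBu, THF, 0 → 50 °C
Reagents that add atoms: methyltriphenylphosphonium bromide, C[P+](c1ccccc1)(c1ccccc1)c1ccccc1.[Br-]
Why: Wittig methylenation of the hydroxy-aldehyde tautomer of the lactol, in which the bulky TIPS group should resist migration to the freed neopentyl alkoxide and the shielded, transiently exposed α-centre should keep its configuration.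

Step 7
Reactants: 8 (3R)-2,2-dimethyl-3-[(triisopropylsilyl)oxy]pent-4-en-1-ol; 3 methyl (2E)-3-iodobut-2-enoate
Product: 10 methyl (2E,6R)-8-hydroxy-3,7,7-trimethyl-6-[(triisopropylsilyl)oxy]oct-2-enoate, via alkylborane 9 (not isolated)
Conditions: 9-BBN-H (2.2 equiv), THF, rt → 40 °C; then 3, Pd(dppf)Cl2 (5 mol%), AsPh3, Cs2CO3, DMF/H2O, rt
Reagents that add atoms: none
Why: Anti-Markovnikov hydroboration with 9-BBN puts boron on C1, and the B-alkyl Suzuki–Miyaura coupling retains the iodide geometry, so the tether ends trans to the ester; any O-borinate at the free hydroxyl is cleaved by the aqueous base.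

Step 8
Reactants: 10 methyl (2E,6R)-8-hydroxy-3,7,7-trimethyl-6-[(triisopropylsilyl)oxy]oct-2-enoate
Product: 11 methyl (2E,6R)-3,7,7-trimethyl-8-oxo-6-[(triisopropylsilyl)oxy]oct-2-enoate
Conditions: Dess–Martin periodinane, CH2Cl2, rt
Reagents that add atoms: none
Why: Dess–Martin oxidation of the neopentyl alcohol gives an aldehyde without α-hydrogens, so neither epimerisation nor β-elimination of the silyloxy group is possible.

Step 9
Reactants: 11 methyl (2E,6R)-3,7,7-trimethyl-8-oxo-6-[(triisopropylsilyl)oxy]oct-2-enoate; 12 diethyl (2-oxobutyl)phosphonate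
Product: 13 methyl (2E,6R,8E)-3,7,7-trimethyl-10-oxo-6-[(triisopropylsilyl)oxy]dodeca-2,8-dienoate
Conditions: 12, NaH, THF, 0 °C; then 11, rt → 45 °C
Reagents that add atoms: none
Why: Horner–Wadsworth–Emmons olefination with the β-ketophosphonate anion should give the (E)-enone, the non-enolisable aldehyde allowing the gentle heating its hindrance may need.

Step 10
Reactants: 13 methyl (2E,6R,8E)-3,7,7-trimethyl-10-oxo-6-[(triisopropylsilyl)oxy]dodeca-2,8-dienoate
Product: 14 methyl (2E,6R,8E,10Z)-10-[(tert-butyldimethylsilyl)oxy]-3,7,7-trimethyl-6-[(triisopropylsilyl)oxy]dodeca-2,8,10-trienoate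
Conditions: TBSOTf, Et3N, CH2Cl2, −78 → 0 °C
Reagents that add atoms: tert-butyldimethylsilyl trifluoromethanesulfonate, CC(C)(C)[Si](C)(C)OS(=O)(=O)C(F)(F)F
Why: Soft enolisation (O-silylation, then deprotonation at C8, the only enolisable site because C4 is quaternary) should give the cross-conjugated 2-silyloxy diene as the (Z)-enol ether, the methyl turning away from the vinyl group, while the enoate is not silylated under these conditions.

Step 11
Reactants: 14 methyl (2E,6R,8E,10Z)-10-[(tert-butyldimethylsilyl)oxy]-3,7,7-trimethyl-6-[(triisopropylsilyl)oxy]dodeca-2,8,10-trienoate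
Product: 15 methyl (1R,2S,4aS,6R,8aR)-3-[(tert-butyldimethylsilyl)oxy]-2,5,5,8a-tetramethyl-6-[(triisopropylsilyl)oxy]-1,2,4a,5,6,7,8,8a-octahydronaphthalene-1-carboxylate (methyl ent-7-silyloxy-3β-silyloxydrim-6-en-11-oate, C8 methyl cis to C11)
Conditions: toluene (0.02 M, degassed), BHT (cat.), sealed base-washed tube, 200 °C
Reagents that add atoms: none
Why: Thermal, concerted but asynchronous [4+2] cycloaddition of the tethered (E)-enoate onto the 2-silyloxy diene, the C5–C10 bond to the enoate β-carbon expected to lead the C8–C9 bond; the closest known reaction type is the type-1 intramolecular Diels–Alder reaction of deca-1,7,9-triene esters and of tethered silyloxy dienes to octalins. Ring A closes through the C5–C10 bond with the C1–C4 tether folded as a chair, and ring B is the new cyclohexene itself, closed by the C5–C10 and C8–C9 bonds together. C9 is fixed relative to C10 by the (E)-enoate geometry (suprafacial addition, C11 cis to C20), C8 by the (Z)-enol ether whose methyl is the outward diene substituent (C17 cis to C11), C5 relative to C10 by the ester-endo, tether-anti transition state (trans fusion), and the absolute sense of all four by C3, whose OTIPS group takes the equatorial site on the chair tether. The step therefore needs endo and diene-face selectivity, the first resting on secondary overlap of the ester with C6/C7 and the second on the equatorial preference of the bulky silyloxy group, while the gem-dimethyl group raises the population of the folded conformer. The trisubstituted dienophile and the new quaternary centre call for about 200 °C, which the two silyl groups and a diene without an inward alkyl group (no 1,5-hydrogen shift) should tolerate; stereoisomers would be separated at this stage.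

Step 12
Reactants: 15 methyl ent-7-[(tert-butyldimethylsilyl)oxy]-3β-[(triisopropylsilyl)oxy]drim-6-en-11-oate
Product: 16 ent-7-[(tert-butyldimethylsilyl)oxy]-3β-[(triisopropylsilyl)oxy]drim-6-en-11-ol
Conditions: LiAlH4, THF, 0 °C; Rochelle salt
Reagents that add atoms: none
Why: Hydride reduction of the hindered ester to the primary alcohol, the TBS enol ether and the TIPS ether being inert to LiAlH4 and to a neutral work-up.

Step 13
Reactants: 16 ent-7-[(tert-butyldimethylsilyl)oxy]-3β-[(triisopropylsilyl)oxy]drim-6-en-11-ol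
Product: 17 ent-7-[(tert-butyldimethylsilyl)oxy]-3β-[(triisopropylsilyl)oxy]drim-6-en-11-al
Conditions: Dess–Martin periodinane, pyridine, CH2Cl2, 0 °C → rt
Reagents that add atoms: none
Why: Buffered Dess–Martin oxidation gives the aldehyde under non-basic, non-acidic conditions that spare the enol ether and do not enolise C9.

Step 14
Reactants: 17 ent-7-[(tert-butyldimethylsilyl)oxy]-3β-[(triisopropylsilyl)oxy]drim-6-en-11-al
Product: 19 ent-3β-[(triisopropylsilyl)oxy]-13,14,15,16-tetranorlabd-11-en-7-one, via vinyl silyl enol ether 18 (not isolated)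
Conditions: Ph3PCH3Br, KHMDS, THF, −78 → 0 °C; then 1 M aq. HCl, THF, rt
Reagents that add atoms: methyltriphenylphosphonium bromide, C[P+](c1ccccc1)(c1ccccc1)c1ccccc1.[Br-]
Why: Wittig methylenation with the non-stabilised ylide at low temperature should outrun enolisation toward C9, and the acidic quench destroys excess ylide before the ketone appears and hydrolyses the TBS enol ether by C6 protonation while the TIPS ether survives; the C8 configuration is immaterial because C8 becomes sp2 in step 15.

Step 15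
Reactants: 19 ent-3β-[(triisopropylsilyl)oxy]-13,14,15,16-tetranorlabd-11-en-7-one
Product: 20 ent-3β-[(triisopropylsilyl)oxy]-13,14,15,16-tetranorlabda-7,11-dien-7-yl trifluoromethanesulfonate
Conditions: Tf2O, 2,6-di-tert-butyl-4-methylpyridine, CH2Cl2, 0 °C → rt
Reagents that add atoms: trifluoromethanesulfonic anhydride, O=S(=O)(OS(=O)(=O)C(F)(F)F)C(F)(F)F
Why: Stang-type enol triflate formation, in which the triflyloxycarbenium ion loses the C8 proton to give the tetrasubstituted C7=C8 triflate, the Zaitsev and thermodynamic isomer because the Δ6 isomer would keep the C8 methyl syn-axial to C20 or in allylic strain with OTf.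

Step 16
Reactants: 20 ent-3β-[(triisopropylsilyl)oxy]-13,14,15,16-tetranorlabda-7,11-dien-7-yl trifluoromethanesulfonate
Product: 21 ent-3β-[(triisopropylsilyl)oxy]-13,14,15,16-tetranorlabda-7,11-diene
Conditions: Pd(OAc)2 (5 mol%), PPh3, HCO2H, Bu3N, DMF, 60 °C
Reagents that add atoms: none
Why: Palladium-catalysed formate reduction of the enol triflate (oxidative addition, decarboxylation of formate to Pd–H, reductive elimination) replaces OTf by H at C7 and so fixes the C7=C8 alkene regiospecifically.

Step 17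
Reactants: 21 ent-3β-[(triisopropylsilyl)oxy]-13,14,15,16-tetranorlabda-7,11-diene; 4 (2E)-3-iodobut-2-en-1-ol
Product: 23 ent-3β-[(triisopropylsilyl)oxy]labda-7,13E-dien-15-ol, via alkylborane 22 (not isolated)
Conditions: 9-BBN-H, THF, rt; then 4, Pd(dppf)Cl2 (5 mol%), AsPh3, Cs2CO3, DMF/H2O, rt
Reagents that add atoms: none
Why: 9-BBN hydroborates only the monosubstituted C11=C12 alkene (boron on C12) and the B-alkyl Suzuki–Miyaura coupling forms C12–C13 with retention of the iodide geometry, giving the 13E allylic alcohol.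

Step 18
Reactants: 24 30-hydroxytriacontanoic acid
Product: 26 30-[(tert-butyldimethylsilyl)oxy]triacontanoic acid, via silyl ester 25 (not isolated)
Conditions: TBSCl (2.5 equiv), imidazole, DMF/THF, 45 °C; then K2CO3, MeOH/THF/H2O, rt; citric acid work-up
Reagents that add atoms: tert-butyldimethylsilyl chloride, CC(C)(C)[Si](C)(C)Cl
Why: Silylation of hydroxyl and carboxyl groups followed by selective cleavage of the labile silyl ester with mild base is the standard protection of an ω-hydroxy acid and leaves the primary TBS ether.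

Step 19
Reactants: 23 ent-3β-[(triisopropylsilyl)oxy]labda-7,13E-dien-15-ol; 26 30-[(tert-butyldimethylsilyl)oxy]triacontanoic acid
Product: 27 ent-3β-[(triisopropylsilyl)oxy]labda-7,13E-dien-15-yl 30-[(tert-butyldimethylsilyl)oxy]triacontanoate
Conditions: DIC, DMAP (cat.), CH2Cl2, 30 °C
Reagents that add atoms: none
Why: Steglich esterification (carbodiimide activation, DMAP acyl transfer) acylates the only free hydroxyl, the primary allylic C15–OH, under neutral conditions that do not ionise the allylic system.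

Step 20
Reactants: 27 ent-3β-[(triisopropylsilyl)oxy]labda-7,13E-dien-15-yl 30-[(tert-butyldimethylsilyl)oxy]triacontanoate
Product: 28 ent-3β-hydroxylabda-7,13E-dien-15-yl 30-hydroxytriacontanoate (target, CNP0303636.1)
Conditions: HF·pyridine, pyridine, THF, 0 °C → rt
Reagents that add atoms: none
Why: Fluoride-assisted cleavage of both Si–O bonds by buffered HF·pyridine, the primary TBS ether first and the hindered C3 TIPS ether more slowly, under conditions too weakly acidic to ionise the allylic ester or move either trisubstituted alkene.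

Compound list
1 | methyl but-2-ynoate | CC#CC(=O)OC | starting material
2 | methyl (2E)-3-(tributylstannyl)but-2-enoate | COC(=O)/C=C(C)/[Sn](CCCC)(CCCC)CCCC | intermediate
3 | methyl (2E)-3-iodobut-2-enoate | COC(=O)/C=C(C)/I | intermediate
4 | (2E)-3-iodobut-2-en-1-ol | OC/C=C(C)/I | intermediate
5 | (S)-(+)-pantolactone, (3S)-3-hydroxy-4,4-dimethyloxolan-2-one | CC1(C)COC(=O)[C@H]1O | starting material
6 | (3S)-4,4-dimethyl-3-[(triisopropylsilyl)oxy]oxolan-2-one | CC1(C)COC(=O)[C@H]1O[Si](C(C)C)(C(C)C)C(C)C | intermediate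
7 | (3S)-4,4-dimethyl-3-[(triisopropylsilyl)oxy]oxolan-2-ol (lactol, both anomers) | CC1(C)COC(O)[C@H]1O[Si](C(C)C)(C(C)C)C(C)C | intermediate
8 | (3R)-2,2-dimethyl-3-[(triisopropylsilyl)oxy]pent-4-en-1-ol | OCC(C)(C)[C@H](O[Si](C(C)C)(C(C)C)C(C)C)C=C | intermediate
9 | 9-[(3R)-5-hydroxy-4,4-dimethyl-3-(triisopropylsilyloxy)pentyl]-9-borabicyclo[3.3.1]nonane | OCC(C)(C)[C@H](O[Si](C(C)C)(C(C)C)C(C)C)CCB1C2CCCC1CCC2 | intermediate (not isolated)
10 | methyl (2E,6R)-8-hydroxy-3,7,7-trimethyl-6-[(triisopropylsilyl)oxy]oct-2-enoate | OCC(C)(C)[C@H](O[Si](C(C)C)(C(C)C)C(C)C)CC/C(C)=C/C(=O)OC | intermediate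
11 | methyl (2E,6R)-3,7,7-trimethyl-8-oxo-6-[(triisopropylsilyl)oxy]oct-2-enoate | O=CC(C)(C)[C@H](O[Si](C(C)C)(C(C)C)C(C)C)CC/C(C)=C/C(=O)OC | intermediate
12 | diethyl (2-oxobutyl)phosphonate | CCC(=O)CP(=O)(OCC)OCC | starting material
13 | methyl (2E,6R,8E)-3,7,7-trimethyl-10-oxo-6-[(triisopropylsilyl)oxy]dodeca-2,8-dienoate | CCC(=O)/C=C/C(C)(C)[C@H](O[Si](C(C)C)(C(C)C)C(C)C)CC/C(C)=C/C(=O)OC | intermediate
14 | methyl (2E,6R,8E,10Z)-10-[(tert-butyldimethylsilyl)oxy]-3,7,7-trimethyl-6-[(triisopropylsilyl)oxy]dodeca-2,8,10-trienoate (key-step precursor) | C/C=C(\O[Si](C)(C)C(C)(C)C)/C=C/C(C)(C)[C@H](O[Si](C(C)C)(C(C)C)C(C)C)CC/C(C)=C/C(=O)OC | intermediate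
15 | methyl (1R,2S,4aS,6R,8aR)-3-[(tert-butyldimethylsilyl)oxy]-2,5,5,8a-tetramethyl-6-[(triisopropylsilyl)oxy]-1,2,4a,5,6,7,8,8a-octahydronaphthalene-1-carboxylate (key-step product; trans-fused, C8 methyl, C11 and C20 mutually cis, 3-OTIPS equatorial) | C[C@@H]1C(O[Si](C)(C)C(C)(C)C)=C[C@@H]2C(C)(C)[C@H](O[Si](C(C)C)(C(C)C)C(C)C)CC[C@@]2(C)[C@@H]1C(=O)OC | intermediate
16 | ent-7-[(tert-butyldimethylsilyl)oxy]-3β-[(triisopropylsilyl)oxy]drim-6-en-11-ol | C[C@@H]1C(O[Si](C)(C)C(C)(C)C)=C[C@@H]2C(C)(C)[C@H](O[Si](C(C)C)(C(C)C)C(C)C)CC[C@@]2(C)[C@@H]1CO | intermediate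
17 | ent-7-[(tert-butyldimethylsilyl)oxy]-3β-[(triisopropylsilyl)oxy]drim-6-en-11-al | C[C@@H]1C(O[Si](C)(C)C(C)(C)C)=C[C@@H]2C(C)(C)[C@H](O[Si](C(C)C)(C(C)C)C(C)C)CC[C@@]2(C)[C@@H]1C=O | intermediate
18 | ent-7-[(tert-butyldimethylsilyl)oxy]-3β-[(triisopropylsilyl)oxy]-13,14,15,16-tetranorlabda-6,11-diene | C[C@@H]1C(O[Si](C)(C)C(C)(C)C)=C[C@@H]2C(C)(C)[C@H](O[Si](C(C)C)(C(C)C)C(C)C)CC[C@@]2(C)[C@@H]1C=C | intermediate (not isolated)
19 | ent-3β-[(triisopropylsilyl)oxy]-13,14,15,16-tetranorlabd-11-en-7-one (C8 drawn as in the adduct; its epimer would serve equally) | C[C@@H]1C(=O)C[C@@H]2C(C)(C)[C@H](O[Si](C(C)C)(C(C)C)C(C)C)CC[C@@]2(C)[C@@H]1C=C | intermediate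
20 | ent-3β-[(triisopropylsilyl)oxy]-13,14,15,16-tetranorlabda-7,11-dien-7-yl trifluoromethanesulfonate | CC1=C(OS(=O)(=O)C(F)(F)F)C[C@@H]2C(C)(C)[C@H](O[Si](C(C)C)(C(C)C)C(C)C)CC[C@@]2(C)[C@@H]1C=C | intermediate
21 | ent-3β-[(triisopropylsilyl)oxy]-13,14,15,16-tetranorlabda-7,11-diene | CC1=CC[C@@H]2C(C)(C)[C@H](O[Si](C(C)C)(C(C)C)C(C)C)CC[C@@]2(C)[C@@H]1C=C | intermediate
22 | 9-{ent-3β-[(triisopropylsilyl)oxy]-13,14,15,16-tetranorlabd-7-en-12-yl}-9-borabicyclo[3.3.1]nonane | CC1=CC[C@@H]2C(C)(C)[C@H](O[Si](C(C)C)(C(C)C)C(C)C)CC[C@@]2(C)[C@@H]1CCB3C4CCCC3CCC4 | intermediate (not isolated)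
23 | ent-3β-[(triisopropylsilyl)oxy]labda-7,13E-dien-15-ol | CC1=CC[C@@H]2C(C)(C)[C@H](O[Si](C(C)C)(C(C)C)C(C)C)CC[C@@]2(C)[C@@H]1CC/C(C)=C/CO | intermediate
24 | 30-hydroxytriacontanoic acid | OC(=O)CCCCCCCCCCCCCCCCCCCCCCCCCCCCCO | starting material
25 | tert-butyldimethylsilyl 30-[(tert-butyldimethylsilyl)oxy]triacontanoate | CC(C)(C)[Si](C)(C)OC(=O)CCCCCCCCCCCCCCCCCCCCCCCCCCCCCO[Si](C)(C)C(C)(C)C | intermediate (not isolated)
26 | 30-[(tert-butyldimethylsilyl)oxy]triacontanoic acid | OC(=O)CCCCCCCCCCCCCCCCCCCCCCCCCCCCCO[Si](C)(C)C(C)(C)C | intermediate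
27 | ent-3β-[(triisopropylsilyl)oxy]labda-7,13E-dien-15-yl 30-[(tert-butyldimethylsilyl)oxy]triacontanoate | CC1=CC[C@@H]2C(C)(C)[C@H](O[Si](C(C)C)(C(C)C)C(C)C)CC[C@@]2(C)[C@@H]1CC/C(C)=C/COC(=O)CCCCCCCCCCCCCCCCCCCCCCCCCCCCCO[Si](C)(C)C(C)(C)C | intermediate
28 | ent-3β-hydroxylabda-7,13E-dien-15-yl 30-hydroxytriacontanoate, (3R,5S,9R,10S) | CC1=CC[C@@H]2C(C)(C)[C@H](O)CC[C@@]2(C)[C@@H]1CC/C(C)=C/COC(=O)CCCCCCCCCCCCCCCCCCCCCCCCCCCCCO | target

Total step count: 20 (16 on the main line, 3 for the two C4 iodides, 1 for the protected acid).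
Longest linear sequence: 16 steps, from 5 to 28 (steps 4–17, 19, 20).

Steps most likely to fail

Step 11. The trisubstituted enoate may add so slowly that thermal loss of the enol silyl group or polymerisation overtakes cycloaddition, or the endo/exo and diene-face discrimination may be poor. The fallback changes the dienophile and keeps the disconnection. Setting out from 14, DIBAL-H (CH2Cl2, −78 °C, Rochelle work-up) should give (2E,6R,8E,10Z)-10-[(tert-butyldimethylsilyl)oxy]-3,7,7-trimethyl-6-[(triisopropylsilyl)oxy]dodeca-2,8,10-trien-1-ol F1. MnO2 (CH2Cl2, rt) should then give (2E,6R,8E,10Z)-10-[(tert-butyldimethylsilyl)oxy]-3,7,7-trimethyl-6-[(triisopropylsilyl)oxy]dodeca-2,8,10-trienal F2. The formyl group is a stronger and more endo-directing activator than the ester, so the intramolecular Diels–Alder reaction of the trienal should run in toluene at roughly 110–140 °C through the same transition-state geometry. It would deliver aldehyde 17 directly, where the route is rejoined; steps 12 and 13 fall away.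

Step 15. Proton loss toward C6 instead of C8 would leak material to the Δ6 enol triflate, and triflylation of the hindered ketone may be sluggish. The fallback fixes the enolate regiochemistry in a separate, equilibrating step. From 19, Me3SiCl/NaI/Et3N in MeCN (thermodynamic silyl enol ether conditions) should give ent-7-(trimethylsilyloxy)-3β-[(triisopropylsilyl)oxy]-13,14,15,16-tetranorlabda-7,11-diene F3, which can be freed from any Δ6 isomer. MeLi (THF, 0 °C) then releases the lithium enolate regiospecifically and PhNTf2 traps it as 20, where the route is rejoined.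

Step 20. Cleavage of the hindered C3 TIPS ether may be slow, and forcing the conditions risks loss or migration of the acyl group. The fallback removes the TIPS group before the ester exists. From 23, TBAF (THF, 50 °C) should give ent-labda-7,13E-diene-3β,15-diol F4. Steglich acylation with 26 (DIC, DMAP, CH2Cl2, 0 °C) should acylate only the primary allylic C15 hydroxyl, the C3 hydroxyl being secondary and flanked by the quaternary C4, to give ent-3β-hydroxylabda-7,13E-dien-15-yl 30-[(tert-butyldimethylsilyl)oxy]triacontanoate F5. Brief HF·pyridine (THF, 0 °C) then removes the primary TBS ether and gives 28.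

Further compounds
F1 | step 11 | (2E,6R,8E,10Z)-10-[(tert-butyldimethylsilyl)oxy]-3,7,7-trimethyl-6-[(triisopropylsilyl)oxy]dodeca-2,8,10-trien-1-ol | C/C=C(\O[Si](C)(C)C(C)(C)C)/C=C/C(C)(C)[C@H](O[Si](C(C)C)(C(C)C)C(C)C)CC/C(C)=C/CO
F2 | step 11 | (2E,6R,8E,10Z)-10-[(tert-butyldimethylsilyl)oxy]-3,7,7-trimethyl-6-[(triisopropylsilyl)oxy]dodeca-2,8,10-trienal | C/C=C(\O[Si](C)(C)C(C)(C)C)/C=C/C(C)(C)[C@H](O[Si](C(C)C)(C(C)C)C(C)C)CC/C(C)=C/C=O
F3 | step 15 | ent-7-(trimethylsilyloxy)-3β-[(triisopropylsilyl)oxy]-13,14,15,16-tetranorlabda-7,11-diene | CC1=C(O[Si](C)(C)C)C[C@@H]2C(C)(C)[C@H](O[Si](C(C)C)(C(C)C)C(C)C)CC[C@@]2(C)[C@@H]1C=C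
F4 | step 20 | ent-labda-7,13E-diene-3β,15-diol | CC1=CC[C@@H]2C(C)(C)[C@H](O)CC[C@@]2(C)[C@@H]1CC/C(C)=C/CO
F5 | step 20 | ent-3β-hydroxylabda-7,13E-dien-15-yl 30-[(tert-butyldimethylsilyl)oxy]triacontanoate | CC1=CC[C@@H]2C(C)(C)[C@H](O)CC[C@@]2(C)[C@@H]1CC/C(C)=C/COC(=O)CCCCCCCCCCCCCCCCCCCCCCCCCCCCCO[Si](C)(C)C(C)(C)C
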